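You have no rate constants for this flask, only two runs that stand flat from their first reading, so you work from what they hold.

in all of them: Q 0.80 M

| flask | E | remark | time |
|---|---|---|---|
| blue | 0.69 M | run made earlier |  |
| amber | 1.4 M | run made earlier |  |
| south-east | 0.560 M |  | 50 min |
| north-west | 1.10 M |  | 50 min |

| run | time / min | J / % | X / % | G / % | D / % | Q / % |
|---|---|---|---|---|---|---|
| blue | 5.00 | 1.8 | 10.3 | 2.3 | 80.8 | 4.2 |
| blue | 10.0 | 2.3 | 9.3 | 3.1 | 81.6 | 3.4 |
| blue | 15.0 | 3.7 | 9.6 | 2.5 | 81.2 | 4.0 |
| blue | 20.0 | 1.6 | 10.3 | 3.6 | 81.5 | 3.9 |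
| blue | 25.0 | 2.2 | 10.4 | 2.6 | 81.0 | 4.2 |
| blue | 30.0 | 1.7 | 10.8 | 3.0 | 80.8 | 4.3 |
| blue | 40.0 | 1.0 | 9.6 | 3.5 | 81.2 | 2.9 |
| amber | 5.00 | 5.7 | 0 | 7.5 | 86.0 | 0.5 |
| amber | 10.0 | 5.4 | 0.1 | 8.1 | 86.2 | 0.9 |
| amber | 15.0 | 5.9 | 0 | 6.9 | 86.3 | 0.4 |
| amber | 20.0 | 5.3 | 0.3 | 8.0 | 86.6 | 0 |
| amber | 25.0 | 5.7 | 0.2 | 7.3 | 87.2 | 0 |
| amber | 30.0 | 6.8 | 0.2 | 7.6 | 86.2 | 0 |
| amber | 40.0 | 5.6 | 0.2 | 7.7 | 85.9 | 0.4 |

(scatter of a reading: 0.5 percentage points)

- which of these there is most of at the end, counted by the Q in it, south-east (D / Q / J / G / X)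
- which of these there is most of at the end, counted by the Q in it, north-west (D / Q / J / G / X)
- the largest of these amounts at the end, in percent of the Q charged, south-east
- the largest of these amounts at the end, in percent of the Q charged, north-west



First question: which charge gives out? In blue the readings of D, G and J add up to the E charged, so you count one E in each and none in X. South-east has 0.700 equivalents of E, so E is the limiting reagent there. North-west has 1.38, so there the Q gives out.

Second question: how does the spent part divide? Take the side ratio, (G + J)/D. Amber reads 0.155, and blue reads 0.0614, so it climbs with E. Divide amber's ratio by the E present midway through the spending, and you have the side coefficient 0.155 /M. Blue, by this coefficient, should read 0.0534, so expect an error of about a point.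

My reckoning: south-east has midpoint E of 0.280 M, so D is 67.1%. North-west has 0.700 M, so D is 90.2%.

The forecast names D and D, at 66.5% and 86.5%, and of north-west it says “so it should behave like amber”. My reckoning stands 3.7 percentage points above the forecast in north-west and 0.60 points above it in south-east.

The flask gives D at 66.0% in south-east and D at 89.9% in north-west.

    Q ⇌ X (K = 2.62, k = 0.0906 /s)
    Q + E → G (k = 0.0133 /M/s)
    E + X → D (k = 1.06 /M/s)
    G ⇌ J (K = 0.686, k = 0.00499 /s)

In south-east, where 0% of the E is left at the end, the running short of E is the main reason D stands at 66.0%, against 92.0% in the same flask with E kept from running short. The coefficient with E at its full charge gives 92.0%. A neighbour of south-east charged with 0.48 M of Q has 1.17 equiv of E and ends with 0% of its Q. Its midpoint E is 0.320 M, so the coefficient gives 95.3%, and that flask stands at 94.6%.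

The earlier runs and the new flask stem from a simulated flask with constants of no real substance, noise included.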